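## The problem

The target is a C20 gibberellin with a 6-5-6-5 skeleton in which ring A (C1–C5, C10) is trans-fused through C5–C10 to the five-membered ring B (C5, C6, C8, C9, C10), while rings C and D form a bicyclo[3.2.1]octane whose bridgehead C13 carries a tertiary allylic hydroxyl beside the C16 exocyclic methylene. The α face of ring A is bridged by a δ-lactone from C19 (on C4) to C20 (on C10), so the two quaternary carbons flanking C5 must carry their one-carbon substituents cis and diaxial, and a third quaternary carbon, C8, is shared by rings B, C and D. Of the eight stereocentres, C13 follows from C8 once the bridge is closed, and C2 carries an equatorial alcohol that is open to thermodynamic control. C4, C5 and C10 are contiguous and have to be set relative to C6, C8 and C9. The 13-hydroxy-16-ene unit rearranges in strong acid, the lactone opens in base, the C7 carboxyl is neopentyl-like, and the lactone screens the α face of a C2 ketone so that hydride would arrive from the wrong side. The feature that opens the structure is the C2 oxygen: read as the remnant of an enol ether C1=C2, it makes ring A a cyclohexene in which C5–C10 and C3–C4 are the two bonds of a Diels–Alder reaction. The diene C10=C1–C2=C3 then sits on C9 and the dienophile C5=C4 on C6, joined by the three atoms C9–C8–C6 that become ring B.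

## Retrosynthesis

**Endgame.** The 2β-alcohol of 30 is taken back to the 2-ketone 29, so that the equatorial alcohol is made last by an electron-transfer reduction. The C7 acid of 29 comes from the primary alcohol 28 and its silyl ether 27; no C–C bond is involved. The lactone C20–O–C19 of 27 is opened to the hydroxy ester 26, which is the hydrolysed form of the enol ether 25. C7 is carried as a silyloxymethyl group. An ester there would make H6 the central proton of a glutaconate, labile in configuration and in double-bond position, and would need a formylacetate on the way.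

**Key disconnection.** In 25 the bonds C5–C10 and C3–C4 are cut together. This removes rings A and B, two quaternary centres and three stereocentres at once, and leads to triene 24, a bicyclo[3.2.1]octane with a dienyl arm on C9 and a Z-enoate arm on C8. Cutting ring B alone (C6–C8 or C5–C6) would leave the hindered C9–C10 bond between two ring systems unsolved. The forward reaction must be a trans-selective intramolecular cycloaddition in which C6 and C9 steer the two π faces.

**Diene arm.** The C1–C2 bond of 24 is cut to the Z-vinyl iodide 22 and stannane 23, which gives the 2-alkoxydiene in one coupling with retention of geometry. Iodide 22 is the ipso-substitution product of vinylsilane 21. Silicon is the placeholder because it survives the chromium, aluminium and base chemistry that an iodide would not.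

**Dienophile arm.** The C5=C4 bond of 21 is cut to aldehyde 19 and phosphonate 20; a Z-selective olefination is required. The C6–C7 bond of 19 (via 18) is cut by removing the hydroxymethyl group, which leads to aldehyde 17. C6 is an acyclic centre next to a quaternary carbon, so it is set by a chiral catalyst. Aldehyde 17 is the reduced form of ester 16.

**Ring D and C8.** The C13–C16 bond of 16 is cut to bromoallyl ketone 15 (vinyl anion onto ketone; C13 follows from C8). The C8–C15 bond of 15 is cut to enone 13 and allylsilane 14, and the C8–C6 bond of 13 (via 12) to enone 10 and ketene acetal 11. Both carbon groups enter at C8 by conjugate addition, the second one anti to the C9 arm. C9 therefore controls C8 through C–C bond formation. Delivering hydrogen to C9 of a preformed bicycle would occur from the exo face and give the wrong epimer.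

**C9 and the C10=C1 geometry.** Enone 10 comes from the achiral ketone 8 by enantiotopos-selective enolisation (9) and dehydrogenation. The C9–C10 bond of 8 (via 7) is cut to the Grignard reagent from bromide 2 and propargyl alcohol 3. The anti-carbomagnesiation fixes the trisubstituted alkene geometry (C1 substituent cis to C20) at the outset. Bromide 2 comes from the commercial alcohol 1.

## Roads not taken

**Alternative 1:** The C12–C13 bond of ring C is cut. The precursor is the A/B lactone A1, which carries an acetyl group on C9 and a spiro cyclopentane-1,2-dione on C8. An amine salt would turn the methyl ketone into an enamine that adds through C12 to one of the two dione carbonyls, giving ketol A2.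
- Merits: ring C and the bridgehead hydroxyl form together under mild, metal-free conditions. C8 is not stereogenic in A1, so one step sets C8 and C13.
- Weak points: A2 still carries an 11-ketone beside the epimerisable C9 and a hindered 16-ketone that must be methylenated next to a free tertiary alcohol, at least three further operations. The dione is largely enolised and the aldol is reversible, so which carbonyl reacts is under thermodynamic control. The whole A/B problem (C4, C5, C10, spiro C8) must be solved first by other chemistry.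
- Comparison: this road installs the C13 hydroxyl without an organometallic step and leaves the C/D part flexible until late. The chosen plan sets against it one step for C4, C5 and C10 and a CD unit that needs no later redox correction.

**Alternative 2:** The C10–C20 bond is cut. The relay compound is fermentation-derived gibberellic acid A3, degraded to the 1(10)-en-2-one A4 whose C19 acid is a (phenylseleno)methyl ester. Bu3SnH would generate an acyloxymethyl radical that adds 6-exo to C10 and closes the lactone, giving A5.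
- Merits: it is clearly the shortest road. C5, C6, C8, C9 and C13 come from A3, the α-oxygenated radical is matched to the enone β-carbon, and the tether forces C20 cis to C19.
- Weak points: it is a partial synthesis that depends on A3 and on several selective degradation steps (removal of the 3-hydroxyl and of the C10 oxygen, enone formation). Ester-tethered radicals cyclise slowly because the ester prefers the conformer that holds radical and alkene apart, so simple reduction competes at the quaternary centre.
- Comparison: on step count and stereochemical certainty this road is better. The chosen plan offers a de novo route from simple materials, either enantiomer, and freedom to vary C2, C7 and C20.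

**Alternative 3:** The C6–C8 bond is cut. In diazo ester A6 ring A and the CD bicycle are already joined through C9–C10 and C8 is a bridgehead C–H. A rhodium carbenoid from Rh2(O2CCPh3)4 would insert into that bond (1,5-insertion) to close ring B and give A7, one deprotection from the target.
- Merits: ring B and the quaternary C8 form last, with every oxygen function in place. Insertion into a tertiary C–H through a five-membered transition state is the favoured mode, and bulky carboxylate ligands suppress cyclopropanation.
- Weak points: a bridgehead C–H is a poorer hydride donor, and C11–H, the allylic C15–H and the 16-ene compete. C6 is set in the insertion itself. Above all, A6 requires an intermolecular union of tertiary C9 with quaternary C10 under stereocontrol, which the plan does not solve.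
- Comparison: the endgame of this road is shorter than the four steps that follow the cycloaddition here. The chosen plan makes C10 quaternary only in the cycloaddition and builds its precursor from standard reactions.

Key step: step 16

Remarks on the chemistry: gibberellin numbering is used for atoms. β is the face carrying H5, H9 and the C15–C16 bridge; α is the face of C20 and the lactone. TBS = tert-butyldimethylsilyl, TBDPS = tert-butyldiphenylsilyl, TMS = trimethylsilyl. Assumption: the sense of the enantioselective deprotonation in step 4 follows that of 4-alkylcyclohexanones; the antipodal amine is equally available.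

## Route

Step 1
Reactants: 1 1,4-dioxaspiro[4.5]decan-8-ol
Product: 2 8-bromo-1,4-dioxaspiro[4.5]decane
Conditions: CBr4, PPh3, CH2Cl2, 0 °C to rt
Reagents that add atoms: tetrabromomethane (BrC(Br)(Br)Br)
Why: Appel reaction of a secondary alcohol under neutral conditions that leave the ketal intact; no stereocentre is involved.

Step 2
Reactants: 2 8-bromo-1,4-dioxaspiro[4.5]decane; 3 prop-2-yn-1-ol
Product: 7 4-[(1Z)-3-hydroxy-1-(trimethylsilyl)prop-1-en-2-yl]cyclohexan-1-one, via Grignard reagent 4 (not isolated), via vinylmagnesium alkoxide 5 (not isolated), via bis-silylated ketal 6 (not isolated)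
Conditions: Mg, THF, 50 °C; then 3 (0.45 equiv), CuI (10 mol%), THF–Et2O, −20 °C to rt; Me3SiCl, rt; then 1 M HCl, THF, rt
Reagents that add atoms: chlorotrimethylsilane (C[Si](C)(C)Cl); water (O)
Why: Copper-catalysed anti-carbomagnesiation of the propargylic alkoxide puts the ring carbon on the internal alkyne carbon and magnesium on the terminal one, held cis to CH2O by chelation. Silylation of that C–Mg bond with retention fixes the C10=C1 geometry (silicon cis to C20), and aqueous acid then frees the alcohol and the ketone.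

Step 3
Reactants: 7 4-[(1Z)-3-hydroxy-1-(trimethylsilyl)prop-1-en-2-yl]cyclohexan-1-one
Product: 8 4-[(1Z)-3-(TBS-oxy)-1-(trimethylsilyl)prop-1-en-2-yl]cyclohexan-1-one
Conditions: t-BuMe2SiCl, imidazole, DMF, rt
Reagents that add atoms: tert-butyl(chloro)dimethylsilane (CC(C)(C)[Si](C)(C)Cl)
Why: Routine silylation of a primary allylic alcohol; protection is placed after the acid step so the silyl ether never meets aqueous acid.

Step 4
Reactants: 8 4-[(1Z)-3-(TBS-oxy)-1-(trimethylsilyl)prop-1-en-2-yl]cyclohexan-1-one
Product: 9 (4R)-silyl enol ether {[(4R)-4-[(1Z)-3-(TBS-oxy)-1-(trimethylsilyl)prop-1-en-2-yl]cyclohex-1-en-1-yl]oxy}trimethylsilane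
Conditions: (S,S)-bis(1-phenylethyl)amine, n-BuLi, LiCl, Me3SiCl (internal quench), THF, −100 to −78 °C
Reagents that add atoms: chlorotrimethylsilane (C[Si](C)(C)Cl)
Why: Enantiotopos-selective deprotonation of a 4-substituted cyclohexanone by a chiral lithium amide. The bulky equatorial substituent locks one chair, so the base distinguishes the two axial α-protons and C9 becomes stereogenic. The (S,S)-amide is chosen because the (R,R)-amide gives the (S)-enol ether with 4-alkylcyclohexanones.

Step 5
Reactants: 9 (4R)-silyl enol ether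
Product: 10 (4R)-4-[(1Z)-3-(TBS-oxy)-1-(trimethylsilyl)prop-1-en-2-yl]cyclohex-2-en-1-one
Conditions: Pd(OAc)2, MeCN, rt
Reagents that add atoms: none
Why: Saegusa–Ito oxidation places the double bond on the side of the ring where the enol ether was and gives the C14=C8 enone regiospecifically. The γ-stereocentre C9 is not touched under these base-free conditions.

Step 6
Reactants: 10 (4R)-4-substituted cyclohex-2-en-1-one; 11 tert-butyl[(1-methoxyethenyl)oxy]dimethylsilane
Product: 12 methyl 2-[(1S,6R)-3-(TBS-oxy)-6-[(1Z)-3-(TBS-oxy)-1-(trimethylsilyl)prop-1-en-2-yl]cyclohex-2-en-1-yl]acetate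
Conditions: t-BuMe2SiOTf (5 mol%), CH2Cl2, −78 °C
Reagents that add atoms: none
Why: Mukaiyama–Michael addition with silyl transfer delivers the C6–C5 acetate unit to C8 and gives the silyl enol ether needed for re-oxidation. Addition should be trans to the C9 arm, but this C8 centre is erased in step 7.

Step 7
Reactants: 12 silyl enol ether ester
Product: 13 methyl 2-[(6R)-3-oxo-6-[(1Z)-3-(TBS-oxy)-1-(trimethylsilyl)prop-1-en-2-yl]cyclohex-1-en-1-yl]acetate
Conditions: Pd(OAc)2, MeCN, rt
Reagents that add atoms: none
Why: Second Saegusa–Ito oxidation; β-hydride loss from C8 regenerates the enone, now with the acetate arm on the β-carbon.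

Step 8
Reactants: 13 β-substituted enone; 14 (2-bromoprop-2-en-1-yl)trimethylsilane
Product: 15 methyl 2-[(1R,2R)-1-(2-bromoprop-2-en-1-yl)-5-oxo-2-[(1Z)-3-(TBS-oxy)-1-(trimethylsilyl)prop-1-en-2-yl]cyclohexyl]acetate
Conditions: TiCl4, CH2Cl2, −78 to −40 °C
Reagents that add atoms: none
Why: Hosomi–Sakurai conjugate allylation of a β,β-disubstituted enone. The allylsilane should attack anti to the neighbouring C9 arm, as in 3,4-disubstituted cyclohexenones, which makes C8 quaternary with the bromoallyl group (C15) trans and the acetate arm (C6) cis to C10.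

Step 9
Reactants: 15 bromoallyl ketone
Product: 16 methyl 2-[(1R,2R,5S)-5-hydroxy-6-methylidene-2-[(1Z)-3-(TBS-oxy)-1-(trimethylsilyl)prop-1-en-2-yl]bicyclo[3.2.1]octan-1-yl]acetate
Conditions: CrCl2 (4 equiv), NiCl2 (2 mol%), DMF, rt
Reagents that add atoms: none
Why: Intramolecular Nozaki–Hiyama–Kishi reaction: the vinylchromium species adds to the C13 ketone through a five-membered ring and leaves the ester untouched. It forms C13–C16, the bridgehead alcohol and the exocyclic methylene at once, and C13 is dictated by the axial C15 arm on C8.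

Step 10
Reactants: 16 bicyclic hydroxy ester
Product: 17 2-[(1R,2R,5S)-5-hydroxy-6-methylidene-2-[(1Z)-3-(TBS-oxy)-1-(trimethylsilyl)prop-1-en-2-yl]bicyclo[3.2.1]octan-1-yl]acetaldehyde
Conditions: i-Bu2AlH (2.2 equiv), CH2Cl2, −78 °C; aq. potassium sodium tartrate
Reagents that add atoms: none
Why: Partial reduction of a hindered ester; the tetrahedral aluminate next to the quaternary carbon should survive at −78 °C, and one equivalent of hydride is consumed by the tertiary hydroxyl.

Step 11
Reactants: 17 bicyclic aldehyde
Product: 18 (2S)-3-hydroxy-2-[(1S,2R,5S)-5-hydroxy-6-methylidene-2-[(1Z)-3-(TBS-oxy)-1-(trimethylsilyl)prop-1-en-2-yl]bicyclo[3.2.1]octan-1-yl]propanal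
Conditions: (R)-2-[diphenyl(trimethylsilyloxy)methyl]pyrrolidine (20 mol%), aq. CH2O, pH 7 buffer (KH2PO4/K2HPO4), toluene, rt
Reagents that add atoms: formaldehyde (C=O)
Why: Enamine-catalysed cross-aldol with formaldehyde (organocatalytic α-hydroxymethylation). The diarylmethyl group of the (R)-catalyst shields one face of the E-enamine, so C7 should enter on the face that gives (S)-C6 under catalyst control. Any antipodal 17 left from step 4 becomes a diastereomer here and can be removed.

Step 12
Reactants: 18 β-hydroxy aldehyde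
Product: 19 (2S)-3-(TBDPS-oxy)-2-[(1S,2R,5S)-5-hydroxy-6-methylidene-2-[(1Z)-3-(TBS-oxy)-1-(trimethylsilyl)prop-1-en-2-yl]bicyclo[3.2.1]octan-1-yl]propanal
Conditions: t-BuPh2SiCl, imidazole, CH2Cl2, 0 °C
Reagents that add atoms: tert-butyl(chloro)diphenylsilane (CC(C)(C)[Si](Cl)(c1ccccc1)c1ccccc1)
Why: Silylation of the primary alcohol, done at once to forestall dehydration or retro-aldol. The tertiary bridgehead alcohol should not react, and the robust silyl group will outlast the later removal of the C20 silyl ether.

Step 13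
Reactants: 19 α-branched aldehyde; 20 methyl 2-[bis(2,2,2-trifluoroethoxy)phosphoryl]propanoate
Product: 21 methyl (2Z,4S)-5-(TBDPS-oxy)-4-[(1S,2R,5S)-5-hydroxy-6-methylidene-2-[(1Z)-3-(TBS-oxy)-1-(trimethylsilyl)prop-1-en-2-yl]bicyclo[3.2.1]octan-1-yl]-2-methylpent-2-enoate
Conditions: KN(SiMe3)2, 18-crown-6, THF, −78 °C
Reagents that add atoms: none
Why: Still–Gennari olefination: the electron-poor phosphonate eliminates fast from the kinetic adduct and should give the Z-trisubstituted enoate (C19 cis to C6). The low temperature protects the C6 centre.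

Step 14
Reactants: 21 vinylsilane enoate
Product: 22 methyl (2Z,4S)-5-(TBDPS-oxy)-4-[(1S,2R,5S)-5-hydroxy-2-[(1Z)-3-(TBS-oxy)-1-iodoprop-1-en-2-yl]-6-methylidenebicyclo[3.2.1]octan-1-yl]-2-methylpent-2-enoate
Conditions: N-iodosuccinimide, (CF3)2CHOH, 0 °C
Reagents that add atoms: N-iodosuccinimide (O=C1CCC(=O)N1I)
Why: Ipso-iododesilylation of a vinylsilane through a β-silyl cation, with retention of alkene geometry. In (CF3)2CHOH this substitution should be much faster than attack of iodine on the electron-poor enoate or on the 16-ene, which is deactivated by the neighbouring C13 oxygen.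

Step 15
Reactants: 22 Z-vinyl iodide; 23 tributyl(1-ethoxyethenyl)stannane
Product: 24 methyl (2Z,4S)-5-(TBDPS-oxy)-4-[(1S,2R,5S)-2-[(2Z)-1-(TBS-oxy)-4-ethoxypenta-2,4-dien-2-yl]-5-hydroxy-6-methylidenebicyclo[3.2.1]octan-1-yl]-2-methylpent-2-enoate
Conditions: Pd2(dba)3 (2.5 mol%), AsPh3, CuI, DMF, rt to 40 °C
Reagents that add atoms: none
Why: Stille coupling with retention at the unhindered CH–I carbon installs C2–C3 as a 2-alkoxydiene in one step, with the C9 tether outside and C20 inside on C10.

Step 16
Reactants: 24 triene (2-ethoxydiene on C9, Z-enoate on C8)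
Product: 25 tetracyclic enol ether (1,2-ene with 2-OEt, 16-methylidene, 13-OH, 4α-CO2Me, 4β-CH3, 10α-CH2OTBS, 6β-CH2OTBDPS, 5β-H, 9β-H)
Conditions: toluene (0.005 M), 2,6-di-tert-butyl-4-methylphenol, Et3N (1 mol%), sealed tube, 170 °C
Reagents that add atoms: none
Why: Thermal type 1 intramolecular Diels–Alder reaction of a 1,3,8-nonatriene, the established route to hydrindanes: diene C10=C1–C2=C3 and dienophile C5=C4 join in one concerted suprafacial step to form C5–C10 and C3–C4. Ring A closes as the new cyclohexene and ring B as the five-membered ring spanned by the tether C9–C8–C6 (fused mode); the tether, not the polarity of the partners, fixes the orientation, which is why heat and not a Lewis acid is used. C4 follows from the Z-enoate geometry (C19 stays cis to C6, C18 cis to H5). C5 is set by C6: allylic 1,3-strain with the cis ester holds H6 in the enoate plane, and the diene can only reach the face on which C8 lies, which puts H5 anti to H6. C10 is set by the diene geometry and by C9: the tether is outside and C20 inside, and the rotamer about C9–C10 with H9 eclipsing C10=C1 exposes the face that places C20 anti to H9. The step needs the tether-anti (exo) transition state that gives the trans ring fusion; there the ester is exo and the C4 methyl endo, the arrangement 2-methylacrylates prefer, and both strain-minimised rotamers fit it. The free 13-hydroxyl and the silyl ethers are spectators; base-washed glass, an inhibitor and a trace of amine protect the enol ether.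

Step 17
Reactants: 25 tetracyclic enol ether
Product: 27 2-oxo 19,20-lactone with 6β-CH2OTBDPS and free 13-OH, via hydroxy keto ester 26 (not isolated)
Conditions: camphorsulfonic acid (cat.), MeOH–H2O, rt; then toluene, 50 °C
Reagents that add atoms: water (O)
Why: Acid hydrolysis of the enol ether gives the C2 ketone, and the primary TBS ether is cleaved while the TBDPS ether should survive. The freed C20 hydroxyl lies 1,3-diaxial to the C19 ester and should close the δ-lactone by transesterification on warming in toluene, which also drains any reversible C2–C20 hemiketal. The still-protected C7 oxygen cannot compete for C19.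

Step 18
Reactants: 27 TBDPS-protected keto lactone
Product: 28 2-oxo 19,20-lactone with 6β-CH2OH and 13-OH
Conditions: HF·pyridine, pyridine, THF, 0 °C to rt
Reagents that add atoms: none
Why: Fluoride cleavage of the silyl ether under weakly acidic conditions, so no alkoxide is formed that could shift the lactone from C20 to C7.

Step 19
Reactants: 28 primary alcohol
Product: 29 13-hydroxy-2-oxo 19,20-lactone 7-oic acid
Conditions: TEMPO (cat.), PhI(OAc)2, MeCN–H2O, rt
Reagents that add atoms: water (O)
Why: Oxoammonium oxidation of the primary alcohol through the aldehyde hydrate to the acid. The tertiary alcohol, ketone, lactone and exocyclic alkene should be inert, and no hindered ester has to be hydrolysed.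

Step 20
Reactants: 29 2-keto acid
Product: 30 target gibberellin (ent-2α,13,20-trihydroxygibberell-16-ene-7,19-dioic acid 19,20-lactone)
Conditions: SmI2, THF, i-PrOH, 0 °C to rt
Reagents that add atoms: none
Why: Electron-transfer (ketyl) reduction of the ketone, which should give the thermodynamically preferred equatorial 2β-alcohol. A borohydride would attack from the open β face and give the axial 2α-epimer, because the lactone bridge blocks the α face.

## Compound list

1 | 1,4-dioxaspiro[4.5]decan-8-ol | OC1CCC2(CC1)OCCO2 | starting material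
2 | 8-bromo-1,4-dioxaspiro[4.5]decane | BrC1CCC2(CC1)OCCO2 | intermediate
3 | prop-2-yn-1-ol | OCC#C | starting material
4 | (1,4-dioxaspiro[4.5]decan-8-yl)magnesium bromide | Br[Mg]C1CCC2(CC1)OCCO2 | intermediate
5 | bromomagnesium (2Z)-3-(bromomagnesio)-2-(1,4-dioxaspiro[4.5]decan-8-yl)prop-2-en-1-olate | Br[Mg]OC/C(=C\[Mg]Br)C1CCC2(CC1)OCCO2 | intermediate
6 | trimethyl{[(2Z)-2-(1,4-dioxaspiro[4.5]decan-8-yl)-3-(trimethylsilyl)prop-2-en-1-yl]oxy}silane | C[Si](C)(C)OC/C(=C\[Si](C)(C)C)C1CCC2(CC1)OCCO2 | intermediate
7 | 4-[(1Z)-3-hydroxy-1-(trimethylsilyl)prop-1-en-2-yl]cyclohexan-1-one | O=C1CCC(CC1)/C(CO)=C/[Si](C)(C)C | intermediate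
8 | 4-[(1Z)-3-(tert-butyldimethylsilyloxy)-1-(trimethylsilyl)prop-1-en-2-yl]cyclohexan-1-one | O=C1CCC(CC1)/C(CO[Si](C)(C)C(C)(C)C)=C/[Si](C)(C)C | intermediate
9 | {[(4R)-4-[(1Z)-3-(tert-butyldimethylsilyloxy)-1-(trimethylsilyl)prop-1-en-2-yl]cyclohex-1-en-1-yl]oxy}trimethylsilane | C[Si](C)(C)OC1=CC[C@@H](CC1)/C(CO[Si](C)(C)C(C)(C)C)=C/[Si](C)(C)C | intermediate
10 | (4R)-4-[(1Z)-3-(tert-butyldimethylsilyloxy)-1-(trimethylsilyl)prop-1-en-2-yl]cyclohex-2-en-1-one | O=C1C=C[C@@H](CC1)/C(CO[Si](C)(C)C(C)(C)C)=C/[Si](C)(C)C | intermediate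
11 | tert-butyl[(1-methoxyethenyl)oxy]dimethylsilane | C=C(OC)O[Si](C)(C)C(C)(C)C | starting material
12 | methyl 2-[(1S,6R)-3-(tert-butyldimethylsilyloxy)-6-[(1Z)-3-(tert-butyldimethylsilyloxy)-1-(trimethylsilyl)prop-1-en-2-yl]cyclohex-2-en-1-yl]acetate | COC(=O)C[C@@H]1C=C(O[Si](C)(C)C(C)(C)C)CC[C@H]1/C(CO[Si](C)(C)C(C)(C)C)=C/[Si](C)(C)C | intermediate
13 | methyl 2-[(6R)-3-oxo-6-[(1Z)-3-(tert-butyldimethylsilyloxy)-1-(trimethylsilyl)prop-1-en-2-yl]cyclohex-1-en-1-yl]acetate | COC(=O)CC1=CC(=O)CC[C@H]1/C(CO[Si](C)(C)C(C)(C)C)=C/[Si](C)(C)C | intermediate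
14 | (2-bromoprop-2-en-1-yl)trimethylsilane | C=C(Br)C[Si](C)(C)C | starting material
15 | methyl 2-[(1R,2R)-1-(2-bromoprop-2-en-1-yl)-5-oxo-2-[(1Z)-3-(tert-butyldimethylsilyloxy)-1-(trimethylsilyl)prop-1-en-2-yl]cyclohexyl]acetate | C=C(Br)C[C@@]1(CC(=O)CC[C@H]1/C(CO[Si](C)(C)C(C)(C)C)=C/[Si](C)(C)C)CC(=O)OC | intermediate
16 | methyl 2-[(1R,2R,5S)-5-hydroxy-6-methylidene-2-[(1Z)-3-(tert-butyldimethylsilyloxy)-1-(trimethylsilyl)prop-1-en-2-yl]bicyclo[3.2.1]octan-1-yl]acetate | C=C1C[C@@]2(C[C@@]1(O)CC[C@H]2/C(CO[Si](C)(C)C(C)(C)C)=C/[Si](C)(C)C)CC(=O)OC | intermediate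
17 | 2-[(1R,2R,5S)-5-hydroxy-6-methylidene-2-[(1Z)-3-(tert-butyldimethylsilyloxy)-1-(trimethylsilyl)prop-1-en-2-yl]bicyclo[3.2.1]octan-1-yl]acetaldehyde | C=C1C[C@@]2(C[C@@]1(O)CC[C@H]2/C(CO[Si](C)(C)C(C)(C)C)=C/[Si](C)(C)C)CC=O | intermediate
18 | (2S)-3-hydroxy-2-[(1S,2R,5S)-5-hydroxy-6-methylidene-2-[(1Z)-3-(tert-butyldimethylsilyloxy)-1-(trimethylsilyl)prop-1-en-2-yl]bicyclo[3.2.1]octan-1-yl]propanal | C=C1C[C@@]2(C[C@@]1(O)CC[C@H]2/C(CO[Si](C)(C)C(C)(C)C)=C/[Si](C)(C)C)[C@@H](CO)C=O | intermediate
19 | (2S)-3-(tert-butyldiphenylsilyloxy)-2-[(1S,2R,5S)-5-hydroxy-6-methylidene-2-[(1Z)-3-(tert-butyldimethylsilyloxy)-1-(trimethylsilyl)prop-1-en-2-yl]bicyclo[3.2.1]octan-1-yl]propanal | C=C1C[C@@]2(C[C@@]1(O)CC[C@H]2/C(CO[Si](C)(C)C(C)(C)C)=C/[Si](C)(C)C)[C@@H](CO[Si](c1ccccc1)(c1ccccc1)C(C)(C)C)C=O | intermediate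
20 | methyl 2-[bis(2,2,2-trifluoroethoxy)phosphoryl]propanoate | COC(=O)C(C)P(=O)(OCC(F)(F)F)OCC(F)(F)F | starting material
21 | methyl (2Z,4S)-5-(tert-butyldiphenylsilyloxy)-4-[(1S,2R,5S)-5-hydroxy-6-methylidene-2-[(1Z)-3-(tert-butyldimethylsilyloxy)-1-(trimethylsilyl)prop-1-en-2-yl]bicyclo[3.2.1]octan-1-yl]-2-methylpent-2-enoate | C=C1C[C@@]2(C[C@@]1(O)CC[C@H]2/C(CO[Si](C)(C)C(C)(C)C)=C/[Si](C)(C)C)[C@@H](CO[Si](c1ccccc1)(c1ccccc1)C(C)(C)C)/C=C(/C)C(=O)OC | intermediate
22 | methyl (2Z,4S)-5-(tert-butyldiphenylsilyloxy)-4-[(1S,2R,5S)-5-hydroxy-2-[(1Z)-3-(tert-butyldimethylsilyloxy)-1-iodoprop-1-en-2-yl]-6-methylidenebicyclo[3.2.1]octan-1-yl]-2-methylpent-2-enoate | C=C1C[C@@]2(C[C@@]1(O)CC[C@H]2/C(CO[Si](C)(C)C(C)(C)C)=C/I)[C@@H](CO[Si](c1ccccc1)(c1ccccc1)C(C)(C)C)/C=C(/C)C(=O)OC | intermediate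
23 | tributyl(1-ethoxyethenyl)stannane | CCOC(=C)[Sn](CCCC)(CCCC)CCCC | starting material
24 | methyl (2Z,4S)-5-(tert-butyldiphenylsilyloxy)-4-[(1S,2R,5S)-2-[(2Z)-1-(tert-butyldimethylsilyloxy)-4-ethoxypenta-2,4-dien-2-yl]-5-hydroxy-6-methylidenebicyclo[3.2.1]octan-1-yl]-2-methylpent-2-enoate | C=C1C[C@@]2(C[C@@]1(O)CC[C@H]2/C(CO[Si](C)(C)C(C)(C)C)=C/C(OCC)=C)[C@@H](CO[Si](c1ccccc1)(c1ccccc1)C(C)(C)C)/C=C(/C)C(=O)OC | intermediate
25 | Diels–Alder adduct: gibberellane tetracycle with 1,2-double bond bearing 2-OEt, 16-methylidene, 13-OH, 4α-CO2Me (C19), 4β-CH3, 10α-CH2OTBS (C20), 6β-CH2OTBDPS (C7), 5β-H, 9β-H | C=C1C[C@]23C[C@@]1(O)CC[C@H]2[C@]4(CO[Si](C)(C)C(C)(C)C)C=C(OCC)C[C@@](C)(C(=O)OC)[C@H]4[C@@H]3CO[Si](c5ccccc5)(c5ccccc5)C(C)(C)C | intermediate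
26 | hydroxy keto ester: as 25 but with a 2-ketone (C1 is CH2) and free 10α-CH2OH | C=C1C[C@]23C[C@@]1(O)CC[C@H]2[C@]4(CO)CC(=O)C[C@@](C)(C(=O)OC)[C@H]4[C@@H]3CO[Si](c5ccccc5)(c5ccccc5)C(C)(C)C | intermediate
27 | 13-hydroxy-2-oxo 19,20-lactone with 6β-CH2OTBDPS (natural configuration at C4, C5, C6, C8, C9, C10, C13) | C=C1C[C@]23C[C@@]1(O)CC[C@H]2[C@]12COC(=O)[C@](C)(CC(=O)C1)[C@H]2[C@@H]3CO[Si](c1ccccc1)(c1ccccc1)C(C)(C)C | intermediate
28 | 13-hydroxy-2-oxo 19,20-lactone with 6β-CH2OH | C=C1C[C@]23C[C@@]1(O)CC[C@H]2[C@]12COC(=O)[C@](C)(CC(=O)C1)[C@H]2[C@@H]3CO | intermediate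
29 | 13-hydroxy-2-oxo 19,20-lactone 7-oic acid (2-oxo analogue of the target) | C=C1C[C@]23C[C@@]1(O)CC[C@H]2[C@]12COC(=O)[C@](C)(CC(=O)C1)[C@H]2[C@@H]3C(=O)O | intermediate
30 | target gibberellin: 2β,13-dihydroxy 19,20-lactone 7-oic acid (ent-2α,13,20-trihydroxygibberell-16-ene-7,19-dioic acid 19,20-lactone) | C=C1C[C@]23C[C@@]1(O)CC[C@H]2[C@]12COC(=O)[C@](C)(C[C@@H](O)C1)[C@H]2[C@@H]3C(=O)O | target

## Step count and weakest steps

Total: 20 steps. Longest linear sequence: 20 steps, from 1 to 30. Compounds 3, 11, 14, 20 and 23 are bought and enter directly.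

**Step 16 (key step).** The orientation is enforced by the tether and not helped by the enol ether, and each new bond ends at a fully substituted carbon, so the cycloaddition may need a temperature at which other thermal processes intervene. These are a 1,5-hydrogen shift from C20 to C3 across the Z-substituted diene and hydrolysis or isomerisation of the enol ether. Discrimination between the tether-anti (trans-fused) and tether-syn (cis-fused) transition states may also be incomplete. The fallback sets out from 24. Mild hydrolysis (oxalic acid on wet silica) gives the methyl ketone, Z-enone F1. With pyrrolidine in MeOH–toluene at 60–80 °C, F1 equilibrates with its 2-amino-1,3-diene, a more electron-rich diene that is formed reversibly and should undergo the same intramolecular cycloaddition at lower temperature. Hydrolysis of the enamine on work-up gives the tetracyclic 2-ketone F2, which under the conditions of step 17 loses the C20 silyl group, lactonises, and rejoins the route at 27.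

**Step 8.** The bromine lowers the nucleophilicity of the allylsilane and the β-carbon of 13 is flanked by the C9 arm, so conjugate addition may be slow and protodesilylation or enone isomerisation may take over. The fallback sets out from 13. Conjugate propargylation with allenyltributylstannane and TiCl4 (a slimmer nucleophile, same anti approach) gives the propargyl ketone F3. A ketyl–alkyne 5-exo-dig cyclisation with SmI2, hexamethylphosphoramide and t-BuOH then forms C13–C16 and the exocyclic methylene, and returns to the route at 16, bypassing step 9 as well.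

**Step 11.** The enamine carbon is neopentyl-like, so turnover may be slow. The β-hydroxy aldehyde can dehydrate or oligomerise before silylation, and the catalyst may be mismatched with the C8 centre, eroding selectivity at C6. The fallback sets out from 16 and replaces catalyst control by an auxiliary. Saponification (LiOH, THF–H2O) gives the carboxylic acid F4. Acylation of lithiated (4R)-4-benzyl-1,3-oxazolidin-2-one through the pivaloyl mixed anhydride gives the imide F5. Its titanium enolate (TiCl4, i-Pr2NEt) with 1,3,5-trioxane gives the hydroxymethyl imide F6, with C6 set by the auxiliary. Silylation (t-BuPh2SiCl, imidazole) gives the silyl ether F7, and LiBH4 removes the auxiliary to give the primary alcohol F8. Dess–Martin oxidation of F8 returns to the route at 19.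

**Step 20.** Protonation of the ketyl-derived intermediate may not be fully under thermodynamic control, leaving a mixture of C2 epimers that are hard to separate as free acids. The fallback sets out from 27, before the acid is unveiled, and replaces thermodynamic control by inversion. NaBH4 (hydride from the open β face) gives the axial 2α-alcohol F9. Mitsunobu inversion (PPh3, diisopropyl azodicarboxylate, 4-nitrobenzoic acid) gives the 2β-nitrobenzoate F10. HF·pyridine frees the C7 hydroxyl and gives the primary alcohol F11, and TEMPO/PhI(OAc)2 oxidation gives the carboxylic acid F12. K2CO3 in MeOH–H2O followed by acidification removes the nitrobenzoate, recloses the lactone and arrives at 30.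

## Further compounds

F1 | step 16 | methyl (2Z,4S)-5-(tert-butyldiphenylsilyloxy)-4-[(1S,2R,5S)-2-[(2Z)-1-(tert-butyldimethylsilyloxy)-4-oxopent-2-en-2-yl]-5-hydroxy-6-methylidenebicyclo[3.2.1]octan-1-yl]-2-methylpent-2-enoate | C=C1C[C@@]2(C[C@@]1(O)CC[C@H]2/C(CO[Si](C)(C)C(C)(C)C)=C/C(C)=O)[C@@H](CO[Si](c1ccccc1)(c1ccccc1)C(C)(C)C)/C=C(/C)C(=O)OC
F2 | step 16 | tetracyclic 2-ketone with 10α-CH2OTBS, 4α-CO2Me, 6β-CH2OTBDPS and 13-OH | C=C1C[C@]23C[C@@]1(O)CC[C@H]2[C@]4(CO[Si](C)(C)C(C)(C)C)CC(=O)C[C@@](C)(C(=O)OC)[C@H]4[C@@H]3CO[Si](c5ccccc5)(c5ccccc5)C(C)(C)C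
F3 | step 8 | methyl 2-[(1R,2R)-5-oxo-1-(prop-2-yn-1-yl)-2-[(1Z)-3-(tert-butyldimethylsilyloxy)-1-(trimethylsilyl)prop-1-en-2-yl]cyclohexyl]acetate | C#CC[C@@]1(CC(=O)CC[C@H]1/C(CO[Si](C)(C)C(C)(C)C)=C/[Si](C)(C)C)CC(=O)OC
F4 | step 11 | carboxylic acid of 16 | C=C1C[C@@]2(C[C@@]1(O)CC[C@H]2/C(CO[Si](C)(C)C(C)(C)C)=C/[Si](C)(C)C)CC(=O)O
F5 | step 11 | N-acyl (4R)-4-benzyl-1,3-oxazolidin-2-one of F4 | C=C1C[C@@]2(C[C@@]1(O)CC[C@H]2/C(CO[Si](C)(C)C(C)(C)C)=C/[Si](C)(C)C)CC(=O)N1[C@H](Cc2ccccc2)COC1=O
F6 | step 11 | hydroxymethylated imide, (S) at C6 | C=C1C[C@@]2(C[C@@]1(O)CC[C@H]2/C(CO[Si](C)(C)C(C)(C)C)=C/[Si](C)(C)C)[C@@H](CO)C(=O)N1[C@H](Cc2ccccc2)COC1=O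
F7 | step 11 | tert-butyldiphenylsilyl ether of F6 | C=C1C[C@@]2(C[C@@]1(O)CC[C@H]2/C(CO[Si](C)(C)C(C)(C)C)=C/[Si](C)(C)C)[C@@H](CO[Si](c1ccccc1)(c1ccccc1)C(C)(C)C)C(=O)N1[C@H](Cc2ccccc2)COC1=O
F8 | step 11 | primary alcohol from reductive removal of the auxiliary (C5 as CH2OH, C7 as CH2OTBDPS) | C=C1C[C@@]2(C[C@@]1(O)CC[C@H]2/C(CO[Si](C)(C)C(C)(C)C)=C/[Si](C)(C)C)[C@@H](CO[Si](c1ccccc1)(c1ccccc1)C(C)(C)C)CO
F9 | step 20 | 2α-alcohol (2-epimer) of the 19,20-lactone with 6β-CH2OTBDPS | C=C1C[C@]23C[C@@]1(O)CC[C@H]2[C@]12COC(=O)[C@](C)(C[C@H](O)C1)[C@H]2[C@@H]3CO[Si](c1ccccc1)(c1ccccc1)C(C)(C)C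
F10 | step 20 | 2β-(4-nitrobenzoate) of the 19,20-lactone with 6β-CH2OTBDPS | C=C1C[C@]23C[C@@]1(O)CC[C@H]2[C@]12COC(=O)[C@](C)(C[C@@H](OC(=O)c4ccc(cc4)[N+](=O)[O-])C1)[C@H]2[C@@H]3CO[Si](c1ccccc1)(c1ccccc1)C(C)(C)C
F11 | step 20 | 2β-(4-nitrobenzoate) with 6β-CH2OH | C=C1C[C@]23C[C@@]1(O)CC[C@H]2[C@]12COC(=O)[C@](C)(C[C@@H](OC(=O)c4ccc(cc4)[N+](=O)[O-])C1)[C@H]2[C@@H]3CO
F12 | step 20 | 2β-(4-nitrobenzoate) of the target acid 30 | C=C1C[C@]23C[C@@]1(O)CC[C@H]2[C@]12COC(=O)[C@](C)(C[C@@H](OC(=O)c4ccc(cc4)[N+](=O)[O-])C1)[C@H]2[C@@H]3C(=O)O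
A1 | alternative 1 | A/B lactone with C9 acetyl and spiro cyclopentane-1,2-dione at C8 | CC(=O)[C@H]1[C@]23COC(=O)[C@](C)(C[C@@H](O[Si](C)(C)C(C)(C)C)C2)[C@H]3[C@H](C(=O)OC)C14CC(=O)C(=O)C4
A2 | alternative 1 | 11,16-dioxo-13-hydroxy tetracycle, 2-silyl ether, C7 methyl ester | O=C1C[C@]23C[C@@]1(O)CC(=O)[C@H]2[C@]12COC(=O)[C@](C)(C[C@@H](O[Si](C)(C)C(C)(C)C)C1)[C@H]2[C@@H]3C(=O)OC
A3 | alternative 2 | gibberellic acid | C[C@@]12[C@H](C=C[C@@]3([C@@H]1[C@@H]([C@]45[C@H]3CC[C@](C4)(C(=C)C5)O)C(=O)O)OC2=O)O
A4 | alternative 2 | 1(10)-en-2-one with C19 (phenylseleno)methyl ester and C7 methyl ester | C=C1C[C@]23C[C@@]1(O)CC[C@H]2C1=CC(=O)C[C@@](C)(C(=O)OC[Se]c2ccccc2)[C@H]1[C@@H]3C(=O)OC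
A5 | alternative 2 | 2-oxo 19,20-lactone C7 methyl ester | C=C1C[C@]23C[C@@]1(O)CC[C@H]2[C@]12COC(=O)[C@](C)(CC(=O)C1)[C@H]2[C@@H]3C(=O)OC
A6 | alternative 3 | C6 diazo ester with ring A lactone joined to the CD bicycle at C9–C10 (C8–H bridgehead), 2,13-diacetate | C=C1C[C@@H]2C[C@@]1(OC(C)=O)CC[C@H]2[C@]12COC(=O)[C@](C)(C[C@@H](OC(C)=O)C1)[C@H]2C(=[N+]=[N-])C(=O)OC
A7 | alternative 3 | 2,13-diacetate C7 methyl ester of the target gibberellin | C=C1C[C@]23C[C@@]1(OC(C)=O)CC[C@H]2[C@]12COC(=O)[C@](C)(C[C@@H](OC(C)=O)C1)[C@H]2[C@@H]3C(=O)OC
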